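Assumption: target 11 has no stereocentre, no stereogenic axis and no C=C bond outside its arenes. It is achiral, so the "single enantiomer" is the constitution itself and no step has to control configuration. Locants: ring A = C1 (bears the ester carbonyl), C2 and C4 (OMe), C6 (pentyl). Ring B = C1' (CO2H), C2' (OMe), C4' (depside oxygen), C6' (propyl).

## The problem

Target 11 is a para-depside: ring A is tied by a single ester, C1–C(=O)–O–C4', to ring B, and with no stereocentre the task is one of connectivity and chemoselectivity. The ester carbonyl lies between the C2 methoxy and the C6 pentyl group, and the phenol that would attack it is para to a carboxyl group, so the usual bond formation pairs a shielded electrophile with a weak nucleophile. Ring B, seen as a resorcylic acid, has two oxygens that must end up different in the wrong order of reactivity: the chelated, sluggish O2' must be methylated while the reactive O4' stays free for acylation, and this sorting, not the ester, costs most steps of a conventional route. The side chains differ (C5 on ring A, C3 on ring B), so the rings cannot come from one building block. The aryl ester does not survive hydroxide, alkoxide or amines, and the di-ortho-substituted, oxygenated acid of ring B loses CO2 in hot acid, so the carboxyl group must be set free last and under neutral conditions. The feature that opens the plan is the position of C4': it stands between C3'–H and C5'–H, meta to both the C2' methoxy and the C6' propyl group, so in a ring B that lacks O4' it carries the only C–H bond without an ortho neighbour, and a sterically governed C–H borylation can single it out. The second half of the feature is on ring A: the carboxylate oxygens lie outside the pocket of C2-OMe and C6-pentyl, so a bond made at oxygen (O–C4') does not feel the hindrance that a bond made at the carbonyl carbon does.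

## Retrosynthesis

**11 ⇒ 10 (cut: O–CH2 bond of a carboxyl mask).**
- The free acid is taken back to its 3,5-dimethylbenzyl ester 10.
- Hydrogenolysis is the one unmasking that is neutral and leaves an aryl ester alone.
- Saponification of a simple alkyl ester would break the depside first.
- A tert-butyl ester would face Lewis-acidic copper triflate in step 5 and strong acid at the end.
- An unsubstituted benzyl group is excluded by step 4, because its open meta and para C–H bonds would be borylated.
- In the 3,5-dimethylbenzyl group every ring C–H lies between two substituents, so the mask is invisible to iridium yet still benzylic.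
- Compound 10 is not simpler than 11, only safe to carry. The forward step must cleave one benzylic C–O bond and nothing else.

**10 ⇒ 3 + 9 (cut: O–C4', the aryl–oxygen bond).**
- Of the two C–O bonds of the depside link, the aryl–oxygen bond is cut, not the acyl–oxygen bond.
- The depside oxygen then belongs to acid 3, and ring B arrives as boronic acid 9.
- Three things speak for this cut. Bond formation moves from the shielded carbonyl carbon to the exposed carboxylate oxygen. Ring B never has to be a phenol, so the O2'/O4' sorting disappears because its precursor has only one oxygen on the ring. The two halves are of similar size.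
- The forward reaction joins two nucleophilic partners (carboxylate O, aryl–B carbon) oxidatively on copper. It must be ipso at boron and must meet no other O- or N-nucleophile.

**9 ⇒ 8 ⇒ 7 (cut: C4'–B).**
- The boron is taken back through pinacol boronate 8 to the C4'–H bond of ester 7.
- Electrophilic substitution of 7, or a direct anodic or photoredox acyloxylation of 7 by 3, would be steered by the methoxy group to C5' or C3'.
- A direct oxidation would also strike the more electron-rich ring A of 3 first.
- Only steric control finds C4', and 7 offers exactly one unhindered aromatic C–H bond.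
- The precursor is a plain 1,2,3-trisubstituted benzene.

**7 ⇒ 6 ⇒ 5 ⇒ 4 (cuts: ester O–CH2; Cα–Cβ of the propyl chain).**
- Ester 7 comes from acid 6 by alkylation at the carboxylate oxygen, again avoiding attack at a di-ortho-substituted carbonyl.
- The propyl chain is cut one carbon out from the ring, which leads through benzylic dianion 5 to commercial 2-methoxy-6-methylbenzoic acid 4.
- The alternative cut at the ring–chain bond would need an aryl–alkyl coupling and a halogenated ring.
- The lateral cut uses the acidity that the ortho carboxylate lends to the methyl group.

**3 ⇒ 2 ⇒ 1 (cut: Cα–Cβ of the pentyl chain).**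
- The same lateral cut takes 3 through dianion 2 to commercial 2,4-dimethoxy-6-methylbenzoic acid 1, in which both methyl ethers and the carboxyl group are already in place.
- One reaction type thus serves both rings, and the different chain lengths come only from the alkyl iodide.
- The forward step must deprotonate the methyl group and not the ring C3–H between the two methoxy groups.

## Roads not taken

**Alternative 1** (the obvious one): cut the acyl–oxygen bond C(=O)–O.
- Forward key step: acid 3 is esterified with benzyl 4-hydroxy-2-methoxy-6-propylbenzoate A2 (trifluoroacetic anhydride or a carbodiimide). This gives benzyl 4-[(2,4-dimethoxy-6-pentylbenzoyl)oxy]-2-methoxy-6-propylbenzoate A3, and hydrogenolysis follows.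
- Cost of the phenol: A2 has to be carved out of benzyl 2,4-dihydroxy-6-propylbenzoate A1. O4' is masked with a group orthogonal to the benzyl ester, a methyl group is forced onto the chelated O2', and O4' is unmasked. All this comes on top of building A1 itself.
- The key step then asks a weak phenol to add to a carbonyl between two ortho groups.
- The chosen plan deletes O4' from the ring-B precursor, which removes the protecting-group sequence and takes the hindered carbon out of the bond-forming event.

**Alternative 2**: cut ring A at its aldol bond C1–C6 together with the acyl–oxygen bond (biomimetic polyketide route).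
- Forward key step: thermolysis of 2,2-dimethyl-6-(2,4-dioxononyl)-4H-1,3-dioxin-4-one A4 releases the acylketene 3,5,7-trioxododec-1-en-1-one A5.
- Phenol A2 traps A5 to give 4-[(benzyloxy)carbonyl]-3-methoxy-5-propylphenyl 3,5,7-trioxododecanoate A6.
- Base-induced aldol cyclisation and dehydration then give benzyl 4-[(2,4-dihydroxy-6-pentylbenzoyl)oxy]-2-methoxy-6-propylbenzoate A7, which is methylated twice to A3.
- The attraction is that the ester is made before the hindrance exists.
- The drawbacks are four. The route still needs A2. The aryloxy group of A6 is a good leaving group, so closure through an enol oxygen with expulsion of A2 competes with the C-aldol. The chelated hydroxyl of A7 needs base and heat that the depside tolerates badly. A4 costs several C-acylations.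

**Alternative 3**: cut the bond C1–C(=O) of ring A.
- Forward key step: palladium-catalysed aryloxycarbonylation of 2-iodo-1,5-dimethoxy-3-pentylbenzene A8 with CO and phenol A2 to A3.
- Oxidative addition and CO insertion at an electron-rich, di-ortho-substituted iodide are slow.
- The acyl–palladium species must again be attacked at the same shielded carbonyl by the same weak nucleophile, and reduction or direct C–O coupling compete.
- A2 with its full sorting sequence is still required, so nothing of the ring-B problem is solved.

Key step: step 5

## Route

Step 1
Reactants: 1 2,4-dimethoxy-6-methylbenzoic acid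
Product: 3 2,4-dimethoxy-6-pentylbenzoic acid, via benzylic dilithio dianion 2 (not isolated)
Conditions: LDA (2.3 equiv), THF, −78 → 0 °C; n-BuI (1.3 equiv), −78 °C → rt; 1 M HCl
Reagents that add atoms: 1-iodobutane, CCCCI; lithium diisopropylamide, [Li+].CC(C)[N-]C(C)C (supplies the lithium of 2)
Why: Lateral lithiation–alkylation of an o-toluic acid dianion: the lithium carboxylate acidifies and stabilises the ortho benzylic position, and an amide base leaves the ring C3–H between the methoxy groups alone. The benzylic carbanion of 2 takes the primary iodide by SN2 while the carboxylate oxygen stays inert.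

Step 2
Reactants: 4 2-methoxy-6-methylbenzoic acid
Product: 6 2-methoxy-6-propylbenzoic acid, via benzylic dilithio dianion 5 (not isolated)
Conditions: LDA (2.3 equiv), THF, −78 → 0 °C; EtI (1.3 equiv), −78 °C → rt; 1 M HCl
Reagents that add atoms: iodoethane, CCI; lithium diisopropylamide, [Li+].CC(C)[N-]C(C)C (supplies the lithium of 5)
Why: Same lateral lithiation–alkylation as step 1 on a ring with a single methoxy group and no doubly activated ring C–H; iodoethane adds the two carbons that turn methyl into propyl.

Step 3
Reactants: 6 2-methoxy-6-propylbenzoic acid
Product: 7 3,5-dimethylbenzyl 2-methoxy-6-propylbenzoate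
Conditions: 3,5-dimethylbenzyl bromide (1.1 equiv), K2CO3, DMF, rt
Reagents that add atoms: 3,5-dimethylbenzyl bromide, Cc1cc(C)cc(CBr)c1
Why: Carboxylate O-alkylation (SN2 at a benzylic bromide): the bond forms at oxygen, so the two ortho groups that block addition–elimination at the carbonyl of 6 do not matter.

Step 4
Reactants: 7 3,5-dimethylbenzyl 2-methoxy-6-propylbenzoate
Product: 9 (4-{[(3,5-dimethylbenzyl)oxy]carbonyl}-3-methoxy-5-propylphenyl)boronic acid, via pinacol boronate 8 (not isolated)
Conditions: [Ir(OMe)(cod)]2 (1.5 mol %), dtbpy (3 mol %), B2pin2 (0.6 equiv), THF, 80 °C; then NaIO4, NH4OAc, acetone–H2O, rt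
Reagents that add atoms: bis(pinacolato)diboron, CC1(C)OB(OC1(C)C)B1OC(C)(C)C(C)(C)O1; water, O
Why: Iridium-catalysed, sterically governed aromatic C–H borylation followed in the same flask by periodate cleavage of the pinacol ester. Of the six aromatic C–H bonds of 7 only C4–H has hydrogen on both sides: C3–H adjoins OMe, C5–H adjoins propyl, and each C–H of the 3,5-dimethylbenzyl ring lies between two substituents. The buffered periodate stage removes pinacol as acetone near neutral pH and does not touch the ester.

Step 5
Reactants: 3 2,4-dimethoxy-6-pentylbenzoic acid; 9 (4-{[(3,5-dimethylbenzyl)oxy]carbonyl}-3-methoxy-5-propylphenyl)boronic acid (1.5 equiv)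
Product: 10 3,5-dimethylbenzyl 4-[(2,4-dimethoxy-6-pentylbenzoyl)oxy]-2-methoxy-6-propylbenzoate
Conditions: Cu(OTf)2 (40 mol %), urea (2 equiv), 4 Å MS, EtOAc, dry air, 60 °C
Reagents that add atoms: none
Why: Chan–Lam-type oxidative O-arylation of a benzoic acid by an arylboronic acid, a known route to aryl benzoates. Acid 3 binds to Cu(II) as its carboxylate (urea takes the proton and keeps copper in solution), the aryl group of 9 passes from boron to copper, a second Cu(II) raises the aryl–copper carboxylate to Cu(III), and C–O reductive elimination releases 10 and Cu(I), which O2 returns to Cu(II). Two nucleophilic partners, a carboxylate oxygen and an aryl–boron carbon, are thereby joined, and the depside oxygen is delivered by ring A. The new bond is made at the carboxylate oxygen, two bonds from C1 and outside the pocket of the C2 methoxy and C6 pentyl groups, so the hindrance that slows every addition to this carbonyl carbon plays no part. The boron-bearing C4' has hydrogen on both sides, so transmetalation and reductive elimination are unhindered, and the coupling is ipso, so the site fixed in step 4 is kept. Chemoselectivity needs the carboxylate to be the only O- or N-nucleophile: neither partner has a free OH or NH, the ring-B carboxyl is esterified, and sieves with dry air hold back hydroxylation of 9 by water. No ring is closed and no stereocentre is formed. The temperature lies far below that of copper-induced protodecarboxylation of ortho-substituted benzoic acids, and the excess of 9 covers protodeboronation and homocoupling.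

Step 6
Reactants: 10 3,5-dimethylbenzyl 4-[(2,4-dimethoxy-6-pentylbenzoyl)oxy]-2-methoxy-6-propylbenzoate
Product: 11 4-[(2,4-dimethoxy-6-pentylbenzoyl)oxy]-2-methoxy-6-propylbenzoic acid (target)
Conditions: H2 (1 atm), 10 % Pd/C, EtOAc, rt; evaporation below 30 °C
Reagents that add atoms: none
Why: Catalytic hydrogenolysis of a benzylic ester C–O bond under neutral conditions; the aryl ester, the three methyl ethers and both arenes are inert. The non-alcoholic solvent excludes transesterification of the depside, and the cold work-up guards against decarboxylation.

## Compound list

1 | 2,4-dimethoxy-6-methylbenzoic acid | Cc1cc(OC)cc(OC)c1C(=O)O | starting material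
2 | dilithio dianion of 1 (lithium 2-(lithiomethyl)-4,6-dimethoxybenzoate), not isolated | [Li]Cc1cc(OC)cc(OC)c1C(=O)O[Li] | intermediate
3 | 2,4-dimethoxy-6-pentylbenzoic acid | CCCCCc1cc(OC)cc(OC)c1C(=O)O | intermediate
4 | 2-methoxy-6-methylbenzoic acid | Cc1cccc(OC)c1C(=O)O | starting material
5 | dilithio dianion of 4 (lithium 2-(lithiomethyl)-6-methoxybenzoate), not isolated | [Li]Cc1cccc(OC)c1C(=O)O[Li] | intermediate
6 | 2-methoxy-6-propylbenzoic acid | CCCc1cccc(OC)c1C(=O)O | intermediate
7 | 3,5-dimethylbenzyl 2-methoxy-6-propylbenzoate | CCCc1cccc(OC)c1C(=O)OCc1cc(C)cc(C)c1 | intermediate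
8 | 3,5-dimethylbenzyl 2-methoxy-6-propyl-4-(4,4,5,5-tetramethyl-1,3,2-dioxaborolan-2-yl)benzoate, not isolated | CCCc1cc(B2OC(C)(C)C(C)(C)O2)cc(OC)c1C(=O)OCc1cc(C)cc(C)c1 | intermediate
9 | (4-{[(3,5-dimethylbenzyl)oxy]carbonyl}-3-methoxy-5-propylphenyl)boronic acid | CCCc1cc(B(O)O)cc(OC)c1C(=O)OCc1cc(C)cc(C)c1 | intermediate
10 | 3,5-dimethylbenzyl 4-[(2,4-dimethoxy-6-pentylbenzoyl)oxy]-2-methoxy-6-propylbenzoate | CCCCCc1cc(OC)cc(OC)c1C(=O)Oc1cc(CCC)c(C(=O)OCc2cc(C)cc(C)c2)c(OC)c1 | intermediate
11 | 4-[(2,4-dimethoxy-6-pentylbenzoyl)oxy]-2-methoxy-6-propylbenzoic acid (CNP0533274.0, achiral) | CCCCCc1cc(OC)cc(OC)c1C(=O)Oc1cc(CCC)c(C(=O)O)c(OC)c1 | target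

## Step count and least certain steps

Total step count: 6. Longest linear sequence: 5 steps (2 → 3 → 4 → 5 → 6, from 4). Step 1 is the convergent branch.

**Step 5 (key step).**
- Most likely failure: the aryl group of the rather electron-poor boronic acid passes to copper too slowly. Protodeboronation, hydroxylation by traces of water and homocoupling then use up 9 before the bulky copper carboxylate of 3 has coupled. Loss of CO2 from 3 on copper is a lesser danger.
- Fallback: it sets out from 9 and 3 and comes back at 10.
- Boronic acid 9 is oxidised (aq. H2O2, THF, rt) to the phenol 3,5-dimethylbenzyl 4-hydroxy-2-methoxy-6-propylbenzoate F1.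
- Acid 3 is turned with trifluoroacetic anhydride in toluene into 2,4-dimethoxy-6-pentylbenzoic trifluoroacetic anhydride F2. This ionises to the linear, unhindered acylium ion and acylates F1 to 10.
- The bond made is then the acyl–oxygen bond of the long-proven depside esterification, yet the phenol still arrives without any sorting of two hydroxyl groups.

**Step 4.**
- Most likely failure: incomplete removal of pinacol, together with loss of boron (protodeboronation, over-oxidation) in the periodate stage, and awkward isolation of the free boronic acid because of boroxine formation. A small leak of the borylation to C3–H beside the slim methoxy group is the second concern.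
- Fallback: it sets out from 8, isolated by chromatography after the first stage, and comes back at 10, passing by 9 and step 5.
- Copper-catalysed iododeboronation (KI, cat. CuI/1,10-phenanthroline, aq. MeOH, air) gives 3,5-dimethylbenzyl 4-iodo-2-methoxy-6-propylbenzoate F3.
- Oxidation (mCPBA, TsOH, MeCN) and capture with 1,3,5-trimethoxybenzene give (4-{[(3,5-dimethylbenzyl)oxy]carbonyl}-3-methoxy-5-propylphenyl)(2,4,6-trimethoxyphenyl)iodonium tosylate F4.
- The potassium salt of 3 (KOtBu) is then O-arylated by F4 in toluene at 110 °C without metal. Ligand coupling at iodine(III) hands over the less electron-rich-free, i.e. more electron-poor, ring-B aryl and leaves the trimethoxyphenyl group on iodine.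

**Step 1.**
- Most likely failure: proton transfer to the strongly basic dianion from the amine or from alkylated product, together with E2 attack on the primary iodide. Both cause incomplete conversion or double alkylation and leave a mixture of acids of like polarity. Ring metalation at C3–H would intrude if a stronger alkyllithium base had to be used.
- Fallback: it sets out from 1 (through dianion 2) and comes back at 3.
- Dianion 2 is added at −78 °C to butanal, a carbonyl addition that outruns proton transfer. Acidic work-up closes the neutral lactone (±)-6,8-dimethoxy-3-propyl-3,4-dihydro-1H-isochromen-1-one F5, which is freed from unreacted 1 by extraction.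
- KOtBu in DMSO opens F5 by E1cB-type elimination to 2,4-dimethoxy-6-[(1E)-pent-1-en-1-yl]benzoic acid F6.
- H2 with Pd/C saturates the chain to give 3. The transient stereocentre of F5 is erased.

**Step 6.**
- Most likely failure: slow hydrogenolysis, because the ester is buried between OMe and propyl and the dimethylated benzyl ring adsorbs poorly on palladium. Long exposure and warm work-up would then invite decarboxylation of the product.
- Fallback: it sets out from 10 and comes back at 11.
- Iodotrimethylsilane (CH2Cl2, 0 °C → rt) silylates the ester carbonyl, and iodide removes the benzylic group by SN2. This gives trimethylsilyl 4-[(2,4-dimethoxy-6-pentylbenzoyl)oxy]-2-methoxy-6-propylbenzoate F7, which cold water hydrolyses to 11.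
- The aryl ester offers no sp3 carbon to iodide, and aryl methyl ethers react much more slowly than a benzylic ester.

## Further compounds

F1 | step 5 | 3,5-dimethylbenzyl 4-hydroxy-2-methoxy-6-propylbenzoate | CCCc1cc(O)cc(OC)c1C(=O)OCc1cc(C)cc(C)c1
F2 | step 5 | 2,4-dimethoxy-6-pentylbenzoic trifluoroacetic anhydride | CCCCCc1cc(OC)cc(OC)c1C(=O)OC(=O)C(F)(F)F
F3 | step 4 | 3,5-dimethylbenzyl 4-iodo-2-methoxy-6-propylbenzoate | CCCc1cc(I)cc(OC)c1C(=O)OCc1cc(C)cc(C)c1
F4 | step 4 | (4-{[(3,5-dimethylbenzyl)oxy]carbonyl}-3-methoxy-5-propylphenyl)(2,4,6-trimethoxyphenyl)iodonium tosylate | CCCc1cc([I+]c2c(OC)cc(OC)cc2OC)cc(OC)c1C(=O)OCc1cc(C)cc(C)c1.Cc1ccc(cc1)S(=O)(=O)[O-]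
F5 | step 1 | (±)-6,8-dimethoxy-3-propyl-3,4-dihydro-1H-isochromen-1-one (racemic) | CCCC1Cc2cc(OC)cc(OC)c2C(=O)O1
F6 | step 1 | 2,4-dimethoxy-6-[(1E)-pent-1-en-1-yl]benzoic acid | CCC/C=C/c1cc(OC)cc(OC)c1C(=O)O
F7 | step 6 | trimethylsilyl 4-[(2,4-dimethoxy-6-pentylbenzoyl)oxy]-2-methoxy-6-propylbenzoate | CCCCCc1cc(OC)cc(OC)c1C(=O)Oc1cc(CCC)c(C(=O)O[Si](C)(C)C)c(OC)c1
A1 | alternative 1 | benzyl 2,4-dihydroxy-6-propylbenzoate | CCCc1cc(O)cc(O)c1C(=O)OCc1ccccc1
A2 | alternative 1 | benzyl 4-hydroxy-2-methoxy-6-propylbenzoate | CCCc1cc(O)cc(OC)c1C(=O)OCc1ccccc1
A3 | alternative 1 | benzyl 4-[(2,4-dimethoxy-6-pentylbenzoyl)oxy]-2-methoxy-6-propylbenzoate | CCCCCc1cc(OC)cc(OC)c1C(=O)Oc1cc(CCC)c(C(=O)OCc2ccccc2)c(OC)c1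
A4 | alternative 2 | 2,2-dimethyl-6-(2,4-dioxononyl)-4H-1,3-dioxin-4-one | CCCCCC(=O)CC(=O)CC1=CC(=O)OC(C)(C)O1
A5 | alternative 2 | 3,5,7-trioxododec-1-en-1-one (acylketene) | CCCCCC(=O)CC(=O)CC(=O)C=C=O
A6 | alternative 2 | 4-[(benzyloxy)carbonyl]-3-methoxy-5-propylphenyl 3,5,7-trioxododecanoate | CCCCCC(=O)CC(=O)CC(=O)CC(=O)Oc1cc(CCC)c(C(=O)OCc2ccccc2)c(OC)c1
A7 | alternative 2 | benzyl 4-[(2,4-dihydroxy-6-pentylbenzoyl)oxy]-2-methoxy-6-propylbenzoate | CCCCCc1cc(O)cc(O)c1C(=O)Oc1cc(CCC)c(C(=O)OCc2ccccc2)c(OC)c1
A8 | alternative 3 | 2-iodo-1,5-dimethoxy-3-pentylbenzene | CCCCCc1cc(OC)cc(OC)c1I
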